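## The problem

Germacrane numbering is used throughout: ring carbons C1–C10, C14 on C10, C15 on C4, and C11–C13 on C7 (C12 is the lactone carbonyl, C13 the acetoxymethyl carbon).

The target is a germacranolide: a ten-membered carbocycle (C1–C10) fused through C6–C7 to a butenolide (O–C6–C7=C11–C12). It carries trans-trisubstituted epoxides at C1–C10 and C4–C5, an (S)-2-methylglycidate ester on C8 and an acetoxymethyl group on C11. A ten-membered ring with two (E)-trisubstituted alkenes (the epoxide precursors) is hard to close. Of the seven stereocenters (1R,4R,5R,6S,8S,10R and 2'S), the four epoxide carbons lie on the outer faces of a crossed (E,E)-1(10),4-diene and can be relayed from C6 through the ring conformation. C8 is separated from C6 by the sp2 carbon C7 and cannot be relayed reliably, and the side-chain centre is independent.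

The tetrasubstituted C7=C11 bond bears four oxidised carbons: C6 and C8 on C7, C12 and C13 on C11, with C6 cis to C12 and C8 cis to C13. This is the substitution pattern of a furan-3,4-dicarboxylate after oxidative ring opening. C7 and C11 are the furan β-carbons, C8 and C13 the α-carbons, and C6 and C12 the two carboxyl carbons. This hidden furan ring (O–C8–C7–C11–C13) is the feature that makes the key step, a [4+2] oxidative dearomatisation, possible.

The groups that will not survive rough treatment are:
- the two epoxides (acid causes transannular cyclisation);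
- the C8 and C13 acyloxy groups, both allylic to an electron-poor alkene (addition–elimination with nucleophiles, E1cB with base);
- the γ-acidic C6–H;
- the glycidate ester.

## Retrosynthesis

**C8–O acyl bond.** Target 26 is cut to alcohol 23 and (S)-2-methyloxirane-2-carboxylic acid 25. This cut comes last because the glycidate and the doubly allylic ester array are the most fragile parts. Acid 25 comes in one oxidation from the chiral alcohol 24, so the 2'S centre is bought. The forward step is an acylation with retention at C8.

**C13 acetate and the C8–H and C13–H bonds.** Monoacetate 23 goes back to diol 22, and 22 to keto-aldehyde 21. Making C8 a ketone turns the one stereocenter that C6 cannot control into a reagent-controlled carbonyl reduction. The primary and secondary hydroxyls of 22 differ enough for selective acetylation.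

**Retro-[4+2] at C8 and C13 (key).** In 21 the C8 ketone and C13 aldehyde are cis on C7=C11, which is a (Z)-ene-1,4-dione. Rejoining C8 and C13 through one oxygen gives furan 19. The neighbouring option, building the butenolide by olefination of a C7 ketone, would carry the C8 stereocenter and a base-sensitive allylic system through the ring closure. The furan has one stereocenter fewer, no tetrasubstituted alkene and no electrophilic allylic ester. The forward step must oxidise only the furan and stop at the dicarbonyl level.

**Both epoxides.** Diepoxide 19 goes back to the (E,E)-diene 18. The forward step relies on attack at the outer faces of the crossed diene, controlled by C6, with the acyl-deactivated furan left alone.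

**C5–C6 bond and lactone C–O bond.** Macrolactone 18 goes back through hydroxy ester 17 to the open-chain iodo aldehyde 16. Among the ring bonds, C5–C6 is chosen for three reasons: it creates the only stereocenter of 18, the C6 aldehyde is non-enolisable, and it sits next to the ester that becomes the lactone. Precursor 16 is acyclic and achiral. The forward step is an asymmetric Nozaki–Hiyama–Kishi ring closure at high dilution, followed by lactonisation.

**C8–C9 bond.** Aldehyde 16 comes from silyl ether 14 by deprotection (15) and oxidation. Compound 14 is cut into bromofuran 12 (as its Grignard reagent 13) and allylic bromide 7. The polarity follows from furan reactivity, since electrophilic bromination selects the future C8.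

**The two building blocks.** Bromofuran 12 comes from commercial dimethyl furan-3,4-dicarboxylate 8 through half-ester 9, hydroxy ester 10 and silyl ether 11. The furan supplies C6, C7, C8, C11, C12 and C13. Bromide 7 comes from pent-4-yn-1-ol 1 through alane 2, vinyl iodide 3, aldehyde 4, ester 5 and alcohol 6. Carboalumination and Wittig olefination set both (E)-alkenes.

## Roads not taken

**Alternative 1:** (the most obvious) Cut C6–C7 and the lactone C–O bond. The forward key step would be an intramolecular Nozaki–Hiyama–Kishi allylation of a farnesal-type C6 aldehyde by a 2-(bromomethyl)acrylate whose γ-carbon is C7 and which already carries a C8 silyl ether. It would give the α-methylene lactone A1. A1 has C7–H and an exocyclic C11=C13 bond, so the target would still need an alkene shift to C7=C11 together with oxidation at C13, in the presence of two reactive ring alkenes. No selective method exists for that. Three stereocenters (C6, C7, C8) would have to be matched in a macrocyclic transition state, and C7 is then destroyed. The chosen plan has the C7=C11 bond and the C13 oxygen latent in the furan from the first step.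

**Alternative 2:** Ring expansion by anionic oxy-Cope rearrangement. Carbinol A2 would be made by adding a (Z)-2-ethoxyvinyl anion to the matching 6-isopropenyl cyclohexenone. The [3,3] shift would form C8–C9, the (E)-C1=C10 bond and the ten-membered ring in dienone A3 without any macrocyclisation. However, the C4=C5 bond is inherited from the six-membered ring as the cis isomer, which cannot give the trans-4,5-epoxide. The C6 ketone would also still need C11–C13 attached at C7 and a stereoselective reduction. The run of corrections after the key step outweighs the gain.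

**Alternative 3:** The same oxidation logic on a non-aromatic diene. The exocyclic s-cis diene lactone A4 (C13=C11–C7=C8) would add singlet oxygen across C8 and C13 and, after O–O reduction, give diol 22 directly. A4 would need an unprecedented macrocyclisation of an allenylmethyl chromium reagent. The C8 configuration would be set only by the face of cycloaddition under substrate control, and an electron-poor diene reacts slowly with singlet oxygen. The furan offers the same four-carbon unit in a stable, commercial, aromatic form and moves C8 control to a reagent-controlled ketone reduction.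

Key step: step 14

Note (step 12): the enantiomer of the oxazoline sulfonamide ligand is chosen to give the (6R)-alcohol 17. The sense of induction is to be confirmed on a model furan aldehyde.

Remark: the C6 descriptor changes from R (17, 18) to S (19 onward) only because epoxidation raises the CIP rank of C5. No bond at C6 is touched.

## Steps

Step 1
Reactants: 1 pent-4-yn-1-ol
Product: 3 (E)-5-iodo-4-methylpent-4-en-1-ol, via (E)-alkenylalane 2 (not isolated)
Conditions: Me3Al, Cp2ZrCl2 (0.25 equiv), CH2Cl2, 0 to 23 °C; then I2, THF, −30 to 0 °C
Reagents that add atoms: trimethylaluminium, C[Al](C)C; iodine, II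
Why: Zirconium-catalysed syn-carboalumination of the terminal alkyne (Negishi carboalumination) puts CH3 on the internal carbon and aluminium on the terminal carbon; iodinolysis of the C–Al bond with retention should give the (E)-vinyl iodide that becomes C5=C4(C15).

Step 2
Reactants: 3 (E)-5-iodo-4-methylpent-4-en-1-ol
Product: 5 ethyl (2E,6E)-7-iodo-2,6-dimethylhepta-2,6-dienoate, via (E)-5-iodo-4-methylpent-4-enal 4 (not isolated)
Conditions: 2-iodoxybenzoic acid, DMSO, 23 °C; then Ph3P=C(CH3)CO2Et, 23 °C
Reagents that add atoms: ethyl 2-(triphenylphosphoranylidene)propanoate, CCOC(=O)C(C)=P(c1ccccc1)(c1ccccc1)c1ccccc1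
Why: Oxidation of the primary alcohol and Wittig olefination in one flask; the stabilised α-methyl ylide should give the (E)-trisubstituted enoate (future C10=C1), and the vinyl iodide is inert to both reagents.

Step 3
Reactants: 5 ethyl (2E,6E)-7-iodo-2,6-dimethylhepta-2,6-dienoate
Product: 6 (2E,6E)-7-iodo-2,6-dimethylhepta-2,6-dien-1-ol
Conditions: i-Bu2AlH, CH2Cl2, −78 °C
Reagents that add atoms: none
Why: 1,2-Reduction of the conjugated ester by the aluminium hydride at low temperature should give the allylic alcohol without touching the vinyl iodide or either alkene geometry.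

Step 4
Reactants: 6 (2E,6E)-7-iodo-2,6-dimethylhepta-2,6-dien-1-ol
Product: 7 (2E,6E)-1-bromo-7-iodo-2,6-dimethylhepta-2,6-diene
Conditions: CBr4, PPh3, CH2Cl2, 0 °C
Reagents that add atoms: tetrabromomethane, BrC(Br)(Br)Br
Why: Appel bromination of the primary allylic alcohol under neutral conditions; SN2 displacement at the unhindered CH2 (future C9) keeps the (E)-alkene in place.

Step 5
Reactants: 8 dimethyl furan-3,4-dicarboxylate
Product: 9 4-(methoxycarbonyl)furan-3-carboxylic acid
Conditions: NaOH (1.0 equiv), THF/H2O, 0 °C; then aq. HCl
Reagents that add atoms: sodium hydroxide, [Na+].[OH-]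
Why: Half-saponification of a symmetric diester; the carboxylate formed first deactivates the second ester, so the symmetry of the furan is broken cleanly.

Step 6
Reactants: 9 4-(methoxycarbonyl)furan-3-carboxylic acid
Product: 10 methyl 4-(hydroxymethyl)furan-3-carboxylate
Conditions: BH3·SMe2, THF, 0 to 23 °C
Reagents that add atoms: none
Why: Borane reduces a free carboxylic acid much faster than a methyl ester (acyloxyborane activation), so only the future C6 reaches the alcohol level while C12 stays an ester.

Step 7
Reactants: 10 methyl 4-(hydroxymethyl)furan-3-carboxylate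
Product: 11 methyl 4-{[tert-butyl(dimethyl)silyl]oxymethyl}furan-3-carboxylate
Conditions: TBSCl, imidazole, DMF, 23 °C
Reagents that add atoms: tert-butyldimethylsilyl chloride, CC(C)(C)[Si](C)(C)Cl
Why: Standard silylation of the primary alcohol; the silyl ether masks the C6 hydroxyl during the halogen–magnesium exchange of step 9.

Step 8
Reactants: 11 methyl 4-{[tert-butyl(dimethyl)silyl]oxymethyl}furan-3-carboxylate
Product: 12 methyl 5-bromo-4-{[tert-butyl(dimethyl)silyl]oxymethyl}furan-3-carboxylate
Conditions: NBS, DMF, 0 °C, dark
Reagents that add atoms: N-bromosuccinimide, O=C1CCC(=O)N1Br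
Why: Electrophilic aromatic bromination of a 3-furoate goes to the α-carbon that is not conjugated with the ester and lies next to the alkyl-bearing carbon (future C8); the other α-carbon (future C13) is deactivated as the β-carbon of the furan acrylate unit.

Step 9
Reactants: 12 methyl 5-bromo-4-{[tert-butyl(dimethyl)silyl]oxymethyl}furan-3-carboxylate; 7 (2E,6E)-1-bromo-7-iodo-2,6-dimethylhepta-2,6-diene
Product: 14 methyl 4-{[tert-butyl(dimethyl)silyl]oxymethyl}-5-[(2E,6E)-7-iodo-2,6-dimethylhepta-2,6-dien-1-yl]furan-3-carboxylate, via furylmagnesium chloride 13 (not isolated)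
Conditions: i-PrMgCl·LiCl, THF, −40 °C; then Li2CuCl4 (5 mol%), 7, −40 to 0 °C
Reagents that add atoms: none
Why: Bromine–magnesium exchange on the 2-bromofuran at low temperature tolerates the ester; copper-catalysed allylation of Grignard reagent 13 with the primary allylic bromide under Li2CuCl4 in THF should take the SN2 course at CH2, forming C8–C9 with the (E)-alkene retained, and the vinyl iodide does not couple under these conditions.

Step 10
Reactants: 14 methyl 4-{[tert-butyl(dimethyl)silyl]oxymethyl}-5-[(2E,6E)-7-iodo-2,6-dimethylhepta-2,6-dien-1-yl]furan-3-carboxylate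
Product: 15 methyl 4-(hydroxymethyl)-5-[(2E,6E)-7-iodo-2,6-dimethylhepta-2,6-dien-1-yl]furan-3-carboxylate
Conditions: HF·pyridine, THF/pyridine, 0 °C
Reagents that add atoms: none
Why: Acidic fluoride cleaves the primary silyl ether without forming the free alkoxide that basic fluoride would generate next to the ester.

Step 11
Reactants: 15 methyl 4-(hydroxymethyl)-5-[(2E,6E)-7-iodo-2,6-dimethylhepta-2,6-dien-1-yl]furan-3-carboxylate
Product: 16 methyl 4-formyl-5-[(2E,6E)-7-iodo-2,6-dimethylhepta-2,6-dien-1-yl]furan-3-carboxylate
Conditions: MnO2, CH2Cl2, 23 °C
Reagents that add atoms: none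
Why: Manganese dioxide oxidises the activated furylmethanol to the furan-3-carbaldehyde (C6) and leaves the trisubstituted alkene, the vinyl iodide and the ester untouched.

Step 12
Reactants: 16 methyl 4-formyl-5-[(2E,6E)-7-iodo-2,6-dimethylhepta-2,6-dien-1-yl]furan-3-carboxylate
Product: 18 (6R,1(10)E,4E)-8,13-epoxygermacra-1(10),4,7,11(13)-tetraen-12,6-olide, via macrocyclic hydroxy ester 17 (not isolated)
Conditions: CrCl2, NiCl2 (cat.), chiral N-[2-(4-isopropyl-4,5-dihydro-1,3-oxazol-2-yl)-6-methylphenyl]methanesulfonamide of the sense that gives the (6R)-alcohol, Et3N, THF/MeCN, 0.003 M, 23 °C; then PPTS, PhMe, 40 °C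
Reagents that add atoms: none
Why: Nozaki–Hiyama–Kishi reaction: zerovalent nickel inserts into the C5–I bond, the alkenyl group passes to trivalent chromium with retention of the (E)-geometry and adds to the non-enolisable C6 aldehyde at high dilution, closing the ten-membered ring in which the furan holds C6 and C9 cis like a rigid (Z)-alkene. The chromium-bound chiral oxazoline sulfonamide selects the aldehyde face and sets C6, and acid-catalysed attack of the C6 hydroxyl on the neighbouring ester then closes the lactone.

Step 13
Reactants: 18 (6R,1(10)E,4E)-8,13-epoxygermacra-1(10),4,7,11(13)-tetraen-12,6-olide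
Product: 19 (1R,4R,5R,6S,10R)-1,10:4,5:8,13-triepoxygermacra-7,11(13)-dien-12,6-olide
Conditions: mCPBA (2.3 equiv), NaHCO3, CH2Cl2, −20 to 0 °C
Reagents that add atoms: 3-chloroperoxybenzoic acid, O=C(OO)c1cccc(Cl)c1
Why: Prilezhaev epoxidation: the strained, electron-rich (E)-trisubstituted ring alkenes should react far faster with buffered peracid than the acyl-deactivated furan. Attack on the exposed outer face of each alkene in the crossed conformation fixed by C6 should give the two trans-epoxides with 1R,10R and 4R,5R configuration; the threo relation of C5–O to C6–O follows from the conformer in which H6 eclipses C4=C5 to avoid allylic 1,3-strain with C15.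

Step 14
Reactants: 19 (1R,4R,5R,6S,10R)-1,10:4,5:8,13-triepoxygermacra-7,11(13)-dien-12,6-olide
Product: 21 (1R,4R,5R,6S,10R)-1,10:4,5-diepoxy-8,13-dioxogermacr-7(11)-en-12,6-olide, via furan endoperoxide 20 (not isolated)
Conditions: O2, visible light, tetraphenylporphyrin (cat.), CH2Cl2, −78 °C; then Me2S, −78 to 0 °C
Reagents that add atoms: dioxygen, O=O
Why: Singlet oxygen, formed by energy transfer from the excited porphyrin, adds to the furan in a concerted suprafacial [4+2] cycloaddition across the two α-carbons C8 and C13 to give the 2,3,7-trioxabicyclo[2.2.1]heptene 20; this transient bicycle is the only ring the step closes (by cycloaddition), and no ring of the target is closed. Dimethyl sulfide then reduces the peroxide bridge and the resulting bis-hemiketal collapses to the C8 ketone and the C13 aldehyde, so that the furan C7–C11 bond becomes the tetrasubstituted C7=C11 double bond of the butenolide. The closest known reaction type is the photooxygenation of 2-alkylfurans to (Z)-ene-1,4-diones with sulfide reduction. No stereocenter is created, since C8 and C13 become sp2 carbons, and the cis relation of C8 to C13 cannot be lost because the lactone ring ties C6 to C12 on the other side of the double bond. The step needs chemoselectivity for the furan over every other π-bond, which is secured because both ring alkenes were epoxidised in step 13. It also needs the oxidation to stop at the dicarbonyl level, which is secured by reducing the endoperoxide at −78 °C under neutral, base-free conditions so that the C13–H bridgehead is not taken on to a carboxyl group. Regiochemistry is not an issue because both α-carbons are oxidised, and release of the strain of the furan-fused five-membered lactone adds driving force while the epoxides are inert to both reagents.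

Step 15
Reactants: 21 (1R,4R,5R,6S,10R)-1,10:4,5-diepoxy-8,13-dioxogermacr-7(11)-en-12,6-olide
Product: 22 (1R,4R,5R,6S,8S,10R)-1,10:4,5-diepoxy-8,13-dihydroxygermacr-7(11)-en-12,6-olide
Conditions: (R)-2-methyl-CBS-oxazaborolidine (1 equiv), catecholborane, PhMe/CH2Cl2, −78 °C; MeOH quench
Reagents that add atoms: none
Why: Corey–Bakshi–Shibata reduction: catecholborane activated by the oxazaborolidine reduces the aldehyde and then the C8 ketone by 1,2-hydride delivery. With the tetrasubstituted butenolide carbon C7 as the large and the C9 methylene as the small substituent, the (R)-catalyst should give the (8S)-alcohol, and the borate formed first at C13 prevents hemiketal formation with the C8 ketone.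

Step 16
Reactants: 22 (1R,4R,5R,6S,8S,10R)-1,10:4,5-diepoxy-8,13-dihydroxygermacr-7(11)-en-12,6-olide
Product: 23 (1R,4R,5R,6S,8S,10R)-13-acetoxy-1,10:4,5-diepoxy-8-hydroxygermacr-7(11)-en-12,6-olide
Conditions: AcCl (1.1 equiv), 2,4,6-collidine, CH2Cl2, −78 °C
Reagents that add atoms: acetyl chloride, CC(=O)Cl
Why: Acylation with acetyl chloride and the hindered base collidine at low temperature should be selective for the primary C13 hydroxyl over the hindered secondary allylic C8 hydroxyl.

Step 17
Reactants: 24 (R)-(2-methyloxiran-2-yl)methanol
Product: 25 (S)-2-methyloxirane-2-carboxylic acid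
Conditions: RuCl3 (cat.), NaIO4, MeCN/CCl4/H2O, 0 to 23 °C
Reagents that add atoms: water, O
Why: Ruthenium tetroxide, regenerated by periodate, oxidises the primary alcohol through the aldehyde hydrate to the carboxylic acid without touching the epoxide or the quaternary stereocenter; the descriptor changes from R to S by CIP priority only.

Step 18
Reactants: 23 (1R,4R,5R,6S,8S,10R)-13-acetoxy-1,10:4,5-diepoxy-8-hydroxygermacr-7(11)-en-12,6-olide; 25 (S)-2-methyloxirane-2-carboxylic acid
Product: 26 (1R,4R,5R,6S,8S,10R)-13-acetoxy-1,10:4,5-diepoxy-8-[(2S)-2-methyloxirane-2-carbonyloxy]germacr-7(11)-en-12,6-olide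
Conditions: EDC·HCl, DMAP, CH2Cl2, 0 to 23 °C
Reagents that add atoms: none
Why: Steglich esterification: the carbodiimide activates acid 25 and DMAP passes the acyl group to the C8 hydroxyl with retention at C8, under near-neutral conditions that spare both ring epoxides, the glycidate epoxide and the allylic acetate.

## Compound list

1 | pent-4-yn-1-ol | C#CCCCO | starting material
2 | dimethylaluminium alkoxide of (E)-5-(dimethylalumanyl)-4-methylpent-4-en-1-ol | C[Al](C)OCCC/C(C)=C/[Al](C)C | intermediate
3 | (E)-5-iodo-4-methylpent-4-en-1-ol | OCCC/C(C)=C/I | intermediate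
4 | (E)-5-iodo-4-methylpent-4-enal | O=CCC/C(C)=C/I | intermediate
5 | ethyl (2E,6E)-7-iodo-2,6-dimethylhepta-2,6-dienoate | CCOC(=O)/C(C)=C/CC/C(C)=C/I | intermediate
6 | (2E,6E)-7-iodo-2,6-dimethylhepta-2,6-dien-1-ol | OC/C(C)=C/CC/C(C)=C/I | intermediate
7 | (2E,6E)-1-bromo-7-iodo-2,6-dimethylhepta-2,6-diene | BrC/C(C)=C/CC/C(C)=C/I | intermediate
8 | dimethyl furan-3,4-dicarboxylate | COC(=O)c1cocc1C(=O)OC | starting material
9 | 4-(methoxycarbonyl)furan-3-carboxylic acid | COC(=O)c1cocc1C(=O)O | intermediate
10 | methyl 4-(hydroxymethyl)furan-3-carboxylate | COC(=O)c1cocc1CO | intermediate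
11 | methyl 4-{[tert-butyl(dimethyl)silyl]oxymethyl}furan-3-carboxylate | COC(=O)c1cocc1CO[Si](C)(C)C(C)(C)C | intermediate
12 | methyl 5-bromo-4-{[tert-butyl(dimethyl)silyl]oxymethyl}furan-3-carboxylate | COC(=O)c1coc(Br)c1CO[Si](C)(C)C(C)(C)C | intermediate
13 | [3-{[tert-butyl(dimethyl)silyl]oxymethyl}-4-(methoxycarbonyl)furan-2-yl]magnesium chloride | COC(=O)c1coc([Mg]Cl)c1CO[Si](C)(C)C(C)(C)C | intermediate
14 | methyl 4-{[tert-butyl(dimethyl)silyl]oxymethyl}-5-[(2E,6E)-7-iodo-2,6-dimethylhepta-2,6-dien-1-yl]furan-3-carboxylate | COC(=O)c1coc(C/C(C)=C/CC/C(C)=C/I)c1CO[Si](C)(C)C(C)(C)C | intermediate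
15 | methyl 4-(hydroxymethyl)-5-[(2E,6E)-7-iodo-2,6-dimethylhepta-2,6-dien-1-yl]furan-3-carboxylate | COC(=O)c1coc(C/C(C)=C/CC/C(C)=C/I)c1CO | intermediate
16 | methyl 4-formyl-5-[(2E,6E)-7-iodo-2,6-dimethylhepta-2,6-dien-1-yl]furan-3-carboxylate | COC(=O)c1coc(C/C(C)=C/CC/C(C)=C/I)c1C=O | intermediate
17 | methyl (6R,1(10)E,4E)-6-hydroxy-8,13-epoxygermacra-1(10),4,7,11(13)-tetraen-12-oate | COC(=O)c1coc2C/C(C)=C/CC/C(C)=C/[C@@H](O)c12 | intermediate
18 | (6R,1(10)E,4E)-8,13-epoxygermacra-1(10),4,7,11(13)-tetraen-12,6-olide | O=C1O[C@@H]2/C=C(C)/CC/C=C(C)/Cc3occ1c32 | intermediate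
19 | (1R,4R,5R,6S,10R)-1,10:4,5:8,13-triepoxygermacra-7,11(13)-dien-12,6-olide | c1oc2C[C@@]3(C)O[C@@H]3CC[C@@]3(C)O[C@@H]3[C@H]4OC(=O)c1c24 | intermediate
20 | 8,13-epidioxy adduct (furan endoperoxide) of 19, bridgeheads C8 and C13 undefined | C12OOC3(O1)C[C@@]4(C)O[C@@H]4CC[C@@]4(C)O[C@@H]4[C@H]4OC(=O)C2=C34 | intermediate
21 | (1R,4R,5R,6S,10R)-1,10:4,5-diepoxy-8,13-dioxogermacr-7(11)-en-12,6-olide | O=CC1=C2C(=O)C[C@@]3(C)O[C@@H]3CC[C@@]3(C)O[C@@H]3[C@H]2OC1=O | intermediate
22 | (1R,4R,5R,6S,8S,10R)-1,10:4,5-diepoxy-8,13-dihydroxygermacr-7(11)-en-12,6-olide | OCC1=C2[C@@H](O)C[C@@]3(C)O[C@@H]3CC[C@@]3(C)O[C@@H]3[C@H]2OC1=O | intermediate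
23 | (1R,4R,5R,6S,8S,10R)-13-acetoxy-1,10:4,5-diepoxy-8-hydroxygermacr-7(11)-en-12,6-olide | CC(=O)OCC1=C2[C@@H](O)C[C@@]3(C)O[C@@H]3CC[C@@]3(C)O[C@@H]3[C@H]2OC1=O | intermediate
24 | (R)-(2-methyloxiran-2-yl)methanol | OC[C@]1(C)CO1 | starting material
25 | (S)-2-methyloxirane-2-carboxylic acid | OC(=O)[C@]1(C)CO1 | intermediate
26 | (1R,4R,5R,6S,8S,10R)-13-acetoxy-1,10:4,5-diepoxy-8-[(2S)-2-methyloxirane-2-carbonyloxy]germacr-7(11)-en-12,6-olide | CC(=O)OCC1=C2[C@@H](OC(=O)[C@]3(C)CO3)C[C@@]3(C)O[C@@H]3CC[C@@]3(C)O[C@@H]3[C@H]2OC1=O | target

## Step count and least certain steps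

Total step count: 18. Longest linear sequence: 13 steps (steps 1–4, 9–16 and 18 from 1; equally steps 5–16 and 18 from 8).

**Step 14 (key step).** The most likely failure is sluggish cycloaddition, because the lactone carbonyl on C11 lowers the electron density of the furan. During a long irradiation the endoperoxide could then rearrange or be oxidised further at the C13–H bridgehead before it is reduced. The fallback replaces the cycloaddition by an ionic oxidative ring opening. It sets out from 19: N-bromosuccinimide and NaHCO3 in aqueous THF at −20 °C attack the more electron-rich α-carbon C8, water is captured at C13, and hydrolysis gives the cyclic bis-hemiketal F1. F1 opens to the keto-aldehyde, and the route is rejoined at 21.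

**Step 12.** The most likely failure is low asymmetric induction at C6, because the strained ten-membered transition state may override the preference of the chromium-bound ligand. Oligomerisation is the second risk. The fallback replaces asymmetric induction by resolution. It sets out from 16: the same Ni/Cr ring closure without chiral ligand gives the racemic hydroxy ester F2, isolated by neutral work-up. Sharpless kinetic resolution (Ti(Oi-Pr)4, D-(−)-diisopropyl tartrate, t-BuOOH, −20 °C) should epoxidise the (6S)-enantiomer at C4=C5 to the erythro epoxy alcohol F3 and leave the (6R)-alcohol 17. Lactonisation of 17 with PPTS rejoins the route at 18.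

**Step 13.** The most likely failure is poor facial selectivity at C1=C10, because only the ring conformation relays C6 to this alkene and a second conformer with C14 turned to the other face may be populated. Partial oxidation of the furan by the peracid is the second risk. The fallback replaces substrate control by reagent control. It sets out from 18 and uses the Shi epoxidation (D-fructose-derived ketone catalyst, Oxone, K2CO3 buffer, MeCN/dimethoxymethane/H2O, 0 °C), which delivers oxygen to the face of (E)-trisubstituted alkenes that gives R,R-epoxides, as both sites require. It returns at 19 and makes no new compound (F0).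

**Step 15.** The most likely failure is a mismatch between catalyst control and the substrate's preference for hydride attack from the ring periphery, leading to the (8R)-alcohol or to mixtures. Conjugate reduction of the electron-poor C7=C11 is the second risk. The fallback accepts the substrate's preference and corrects C8 at the end. It sets out from 21: Luche reduction (NaBH4, CeCl3, MeOH, −78 °C) gives, in the mismatched case, the (8R)-diol F4. Selective acetylation as in step 16 gives the (8R)-monoacetate F5. Mitsunobu esterification of F5 with acid 25 (PPh3, DIAD, PhMe, 0 °C) inverts C8 and rejoins the route at 26.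

## Further compounds

F1 | step 14 | (1R,4R,5R,6S,10R)-1,10:4,5:8,13-triepoxy-8,13-dihydroxygermacr-7(11)-en-12,6-olide (cyclic bis-hemiketal, C8 and C13 undefined) | OC1OC2(O)C[C@@]3(C)O[C@@H]3CC[C@@]3(C)O[C@@H]3[C@H]3OC(=O)C1=C23
F2 | step 12 | racemic methyl (1(10)E,4E)-6-hydroxy-8,13-epoxygermacra-1(10),4,7,11(13)-tetraen-12-oate | COC(=O)c1coc2C/C(C)=C/CC/C(C)=C/C(O)c12
F3 | step 12 | methyl (4R,5R,6R,1(10)E)-4,5:8,13-diepoxy-6-hydroxygermacra-1(10),7,11(13)-trien-12-oate | COC(=O)c1coc2C/C(C)=C/CC[C@@]3(C)O[C@@H]3[C@H](O)c12
F0 | step 13 | none | none
F4 | step 15 | (1R,4R,5R,6S,8R,10R)-1,10:4,5-diepoxy-8,13-dihydroxygermacr-7(11)-en-12,6-olide | OCC1=C2[C@H](O)C[C@@]3(C)O[C@@H]3CC[C@@]3(C)O[C@@H]3[C@H]2OC1=O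
F5 | step 15 | (1R,4R,5R,6S,8R,10R)-13-acetoxy-1,10:4,5-diepoxy-8-hydroxygermacr-7(11)-en-12,6-olide | CC(=O)OCC1=C2[C@H](O)C[C@@]3(C)O[C@@H]3CC[C@@]3(C)O[C@@H]3[C@H]2OC1=O
A1 | alternative 1 | (6α,7α-H,8α)-8-[tert-butyl(dimethyl)silyl]oxygermacra-1(10)E,4E,11(13)-trien-12,6-olide | C=C1[C@@H]2[C@@H](O[Si](C)(C)C(C)(C)C)C/C(C)=C/CC/C(C)=C/[C@H]2OC1=O
A2 | alternative 2 | 1-[(Z)-2-ethoxyethenyl]-3-methyl-6-(prop-1-en-2-yl)cyclohex-2-en-1-ol | CCO/C=C\C1(O)C=C(C)CCC1C(C)=C
A3 | alternative 2 | (1(10)E,4Z)-8-ethoxy-11,12,13-trinorgermacra-1(10),4-dien-6-one | CCOC1CC(=O)/C=C(C)\CC/C=C(C)/C1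
A4 | alternative 3 | (6R,1(10)E,4E,7Z)-germacra-1(10),4,7,11(13)-tetraen-12,6-olide | C=C1C(=O)O[C@@H]2/C=C(C)/CC/C=C(C)/C/C=C/12
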